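**Plan**
The retrosynthesis cuts, in order, the C3–O angelate ester, the C8=C17 methylene (Wittig), the C6–C7 bond of ring B (radical ring closure), the C9–C10 bond (Ireland–Claisen through a C6–O ester link) and the C13–CH3/C14–C15 bonds of the side chain (alkyne methylalumination).
Forward, ring A is made from (R)-carvone: its ring carbons become C1–C5 and C10, its methyl becomes C20, and its isopropenyl group is excised to the C3 oxygen. The side-chain acid comes from 5-chloropent-1-yne, the two halves are joined as an ester, the [3,3] shift forms C9–C10, and ring B is closed last.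
The enabling feature is the exocyclic C5=C6 methylene on ring A, flanked by the quaternary C4 and C10. A C7 radical next to the C8 carbonyl can only attack the free terminus C6, and the resulting tertiary C5 radical is covered on one face by the syn-axial methyls on C4 and C10.
Stereochemistry: C3 comes from the carvone centre (Criegee rearrangement with retention) and C4 from alkylation anti to the isopropenyl group. C10 comes from the Claisen shift anti to the axial C4 methyl of an acetal-locked ring A, C5 from hydrogen-atom transfer, and C9 from equilibration next to the C8 ketone. The 13E alkene comes from syn-carbometalation and the Z ester from angelic acid.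
The C8 ketone serves as radical-stabilising group, epimerisation handle and precursor of the exocyclic methylene. The p-methoxybenzylidene acetal is a temporary ring that is removed before acylation.

Key step: step 15

Remark: atoms carry labdane numbers throughout (ring A = C1–C5 and C10, ring B = C5–C10; C18 = oxygenated carbon on C4, C19 = methyl on C4, C20 = methyl on C10), and 4-methoxybenzyl chloromethyl ether and (tributylstannyl)methanol are taken as purchasable reagents.

**Step 1**
Reactants: 1 (R)-(−)-carvone
Product: 3 6-methylcarvone (both epimers at the new centre), via lithium dienolate 2 (not isolated)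
Conditions: LiN(i-Pr)2, THF, −78 °C; MeI, −78 → 0 °C
Reagents that add atoms: iodomethane (CI)
Why: Kinetic deprotonation of the enone at the CH2 next to the carbonyl and C-methylation (ketone enolate alkylation) should install C19; the new centre is re-enolised in step 2, so its configuration is immaterial.

**Step 2**
Reactants: 3 6-methylcarvone
Product: 5 ring A enone with quaternary C4 (C18H2OPMB trans to isopropenyl), via lithium enolate 4 (not isolated)
Conditions: LiN(i-Pr)2, THF, −78 °C; 4-methoxybenzyl chloromethyl ether, −78 → −20 °C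
Reagents that add atoms: 4-methoxybenzyl chloromethyl ether (COc1ccc(COCCl)cc1)
Why: Enolate alkylation with an alkoxymethyl chloride should create the quaternary C4; the electrophile is expected to enter anti to the adjacent isopropenyl group, which places C18 trans and C19 cis to the future C3 oxygen.

**Step 3**
Reactants: 5 ring A enone with isopropenyl group
Product: 7 ring A enone C3 acetate, via α-methoxy hydroperoxide 6 (not isolated)
Conditions: O3, CH2Cl2/MeOH, −78 °C; then Ac2O, Et3N, DMAP, −78 → 25 °C
Reagents that add atoms: ozone (O=[O+][O-]); methanol (CO)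
Why: Ozonolysis of the electron-rich 1,1-disubstituted alkene (the enone C=C is deactivated) in methanol gives the methoxy hydroperoxide; its acetylation should trigger the Criegee rearrangement, in which the ring carbon migrates to oxygen with retention, so the carvone stereocentre becomes the C3–O centre and the acetyl group is the former isopropenyl C–CH3 unit.

**Step 4**
Reactants: 7 ring A enone C3 acetate
Product: 9 C5–C10 enol triflate, via lithium enolate 8 (not isolated)
Conditions: LiBH(s-Bu)3 (1.05 equiv), THF, −78 °C; PhNTf2, −78 → 0 °C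
Reagents that add atoms: N-phenylbis(trifluoromethanesulfonimide) (O=S(=O)(N(c1ccccc1)S(=O)(=O)C(F)(F)F)C(F)(F)F)
Why: Conjugate hydride addition to the β-unsubstituted enone should give the tetrasubstituted C5–C10 enolate regiospecifically, which is trapped on oxygen (enolate triflation); no stereocentre is formed.

**Step 5**
Reactants: 9 C5–C10 enol triflate acetate
Product: 10 hydroxy enol triflate
Conditions: K2CO3 (0.2 equiv), MeOH, 0 → 25 °C
Reagents that add atoms: none
Why: Base-catalysed transesterification should free the C3–OH; the vinyl triflate and the PMB ether are inert, and with the ketone masked as the enol triflate there is no retro-aldol pathway.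

**Step 6**
Reactants: 10 hydroxy enol triflate
Product: 11 p-methoxybenzylidene acetal triflate
Conditions: DDQ (1.2 equiv), 4 Å molecular sieves, CH2Cl2, 0 °C
Reagents that add atoms: none
Why: Anhydrous DDQ oxidation of the PMB ether to the benzylic oxocarbenium ion and capture by the C3–OH (oxidative acetalisation) should give the trans-fused 1,3-dioxane with equatorial aryl group; this temporary ring locks ring A with C19 axial.

**Step 7**
Reactants: 11 p-methoxybenzylidene acetal triflate
Product: 12 ring A allylic alcohol (C6 = CH2OH on C5)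
Conditions: (tributylstannyl)methanol, Pd(PPh3)4 (10 mol %), LiCl, 1,4-dioxane, 100 °C
Reagents that add atoms: (tributylstannyl)methanol (CCCC[Sn](CO)(CCCC)CCCC)
Why: Stille coupling of the enol triflate with the hydroxymethylstannane should install C6 directly at the alcohol oxidation level, LiCl assisting the transmetalation.

**Step 8**
Reactants: 13 5-chloropent-1-yne
Product: 15 (E)-6-chloro-3-methylhex-2-en-1-ol, via alkenyldimethylalane 14 (not isolated)
Conditions: Me3Al, Cp2ZrCl2 (0.25 equiv), CH2Cl2, 0 → 25 °C; then n-BuLi, THF, −78 °C; (CH2O)n, −78 → 25 °C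
Reagents that add atoms: trimethylaluminium (C[Al](C)C); formaldehyde from paraformaldehyde (C=O)
Why: Zirconium-catalysed syn-methylalumination of the terminal alkyne (Negishi carboalumination) followed by hydroxymethylation of the alanate should give the trisubstituted allylic alcohol; the syn addition fixes the 13E geometry.

**Step 9**
Reactants: 15 (E)-6-chloro-3-methylhex-2-en-1-ol
Product: 16 TBDPS ether of 15
Conditions: t-BuPh2SiCl, imidazole, CH2Cl2, 25 °C
Reagents that add atoms: tert-butylchlorodiphenylsilane (CC(C)(C)[Si](Cl)(c1ccccc1)c1ccccc1)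
Why: Standard silylation of the primary allylic alcohol gives an ether that should survive the organometallic, radical and basic steps that follow.

**Step 10**
Reactants: 16 TBDPS ether of the chloro alcohol
Product: 18 (E)-7-[(tert-butyldiphenylsilyl)oxy]-5-methylhept-5-enoic acid, via alkylmagnesium chloride 17 (not isolated)
Conditions: Mg, I2 (cat.), THF, 60 °C; then CO2, −20 → 25 °C; aqueous HCl to pH 3
Reagents that add atoms: carbon dioxide (O=C=O)
Why: Grignard formation from the primary chloride and carboxylation should add C8; the radical on the way to the Grignard reagent has no favourable ring closure onto the remote alkene.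

**Step 11**
Reactants: 12 ring A allylic alcohol; 18 side-chain acid
Product: 19 allylic ester
Conditions: DCC, DMAP (cat.), CH2Cl2, 0 → 25 °C
Reagents that add atoms: none
Why: Steglich esterification of the primary allylic alcohol with the unhindered acid should join the two halves through the C6–O–C8 link needed for the sigmatropic shift.

**Step 12**
Reactants: 19 allylic ester
Product: 22 rearranged acid with quaternary C10 and exocyclic C5=C6 (C9 epimers), via silyl ketene acetal 20 (not isolated), via trimethylsilyl ester 21 (not isolated)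
Conditions: LiN(i-Pr)2, Me3SiCl/Et3N, THF, −78 → 25 °C; then toluene, 90 °C; then MeOH/H2O, work-up at pH 5
Reagents that add atoms: none
Why: Ireland–Claisen rearrangement of the silyl ketene acetal should form C9–C10 and move the ring alkene into the exocyclic C5=C6 position; C10 is set by approach of the six-membered array on the ring face opposite the axial C19 methyl of the acetal-locked half-chair (C20 ends cis to C19), while C9 is not controlled and is corrected in step 15.

**Step 13**
Reactants: 22 rearranged acid
Product: 23 methyl ketone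
Conditions: MeLi (3 equiv), Et2O, 0 → 25 °C; inverse quench into aqueous NH4Cl
Reagents that add atoms: methyllithium ([Li]C)
Why: Addition of MeLi to the lithium carboxylate gives a dilithio gem-diolate that cannot add a second equivalent and should collapse to the methyl ketone on work-up, which brings in C7.

**Step 14**
Reactants: 23 methyl ketone
Product: 25 bromomethyl ketone, via silyl enol ether 24 (not isolated)
Conditions: LiN(i-Pr)2, Me3SiCl, THF, −78 °C; then N-bromosuccinimide, THF, −78 → 0 °C
Reagents that add atoms: N-bromosuccinimide (O=C1CCC(=O)N1Br)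
Why: Kinetic enolisation should occur at the methyl group, because the C9 hydrogen is tertiary and neopentylic; bromination of the silyl enol ether is much faster than attack of the reagent on the isolated alkenes.

**Step 15**
Reactants: 25 bromomethyl ketone
Product: 27 ring B ketone with trans ring fusion and equatorial side chain, via C9-epimeric decalones 26 (not isolated)
Conditions: (Me3Si)3SiH (1.3 equiv) and AIBN (0.2 equiv) added over 8 h to 25 (0.005 M), benzene, 80 °C; then NaOMe, MeOH/THF, 25 °C
Reagents that add atoms: none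
Why: Bromine abstraction by the silyl radical gives the C7 radical stabilised by the C8 carbonyl, which adds to the free terminus C6 of the exocyclic C5=C6 methylene and closes ring B in the 6-endo-trig mode, after which the tertiary C5 radical takes a hydrogen atom from the silane; the closest known reaction type is the reductive 6-endo cyclisation of α-halo ketone radicals onto 1,1-disubstituted alkenes. The 5-exo alternative would need bond formation at C5, which lies between the quaternary C4 and C10, so the endo regiochemistry is enforced by the substrate. The new C5 stereocentre is set in the hydrogen-atom transfer: the α face of the radical is covered by the syn-axial methyls C19 and C20 of the acetal-locked chair, so hydrogen should arrive from the β face and give the trans ring fusion. C9, which enters as a mixture, is now α to the ring ketone and is funnelled by methoxide equilibration into the epimer with the equatorial side chain. The step needs ring closure to outrun direct reduction of the C7 radical, which slow silane addition at high dilution secures, and the remote C13=C14 alkene is left alone because no small-ring closure onto it is available.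

**Step 16**
Reactants: 27 ring B ketone
Product: 28 8(17)-methylene decalin
Conditions: Ph3PCH3Br, KOtBu, toluene, 90 °C
Reagents that add atoms: methyltriphenylphosphonium bromide (C[P+](c1ccccc1)(c1ccccc1)c1ccccc1.[Br-])
Why: Wittig methylenation of the C8 ketone should give the exocyclic alkene; any enolisation toward C9 under the basic conditions returns the same thermodynamic epimer.

**Step 17**
Reactants: 28 8(17)-methylene decalin acetal
Product: 29 C3,C18-diol
Conditions: AcOH/THF/H2O (3:1:1), 40 °C
Reagents that add atoms: none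
Why: Mild acid hydrolysis should remove the electron-rich benzylidene acetal without cleaving the TBDPS ether or isomerising the exocyclic alkene.

**Step 18**
Reactants: 29 C3,C18-diol
Product: 30 C18 TBS ether with free C3–OH
Conditions: t-BuMe2SiCl (1.1 equiv), imidazole, CH2Cl2, 0 °C
Reagents that add atoms: tert-butylchlorodimethylsilane (CC(C)(C)[Si](C)(C)Cl)
Why: Silylation should be selective for the primary C18–OH over the secondary, neopentylic C3–OH.

**Step 19**
Reactants: 30 C18 TBS ether with free C3–OH
Product: 31 C3 angelate bis-silyl ether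
Conditions: angelic acid, 2,4,6-trichlorobenzoyl chloride, Et3N, toluene, 25 °C; then 30, toluene, 80 °C
Reagents that add atoms: angelic acid (C/C=C(/C)C(=O)O)
Why: Yamaguchi-type mixed-anhydride acylation run without DMAP is the known way to acylate hindered secondary alcohols with angelic acid while avoiding Z to E isomerisation to the tiglate.

**Step 20**
Reactants: 31 C3 angelate bis-silyl ether
Product: 32 target CNP0118197.1
Conditions: HF·pyridine, pyridine/THF, 0 → 25 °C
Reagents that add atoms: none
Why: Buffered fluoride should cleave both primary silyl ethers without hydrolysing or isomerising the angelate, moving it to the C18 oxygen, or touching the alkenes.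

**Compound list**
1 | (R)-(−)-carvone, (5R)-2-methyl-5-(prop-1-en-2-yl)cyclohex-2-en-1-one | CC1=CC[C@@H](C(C)=C)CC1=O | starting material
2 | lithium dienolate of 1 (deprotonated at the CH2 next to C=O) | CC1=CC[C@@H](C(C)=C)C=C1O[Li] | intermediate
3 | 6-methylcarvone, (5R)-2,6-dimethyl-5-(prop-1-en-2-yl)cyclohex-2-en-1-one, both epimers at C6 | CC1=CC[C@@H](C(C)=C)C(C)C1=O | intermediate
4 | lithium enolate of 3 | CC1=CC[C@@H](C(C)=C)C(C)=C1O[Li] | intermediate
5 | (5S,6R)-6-{[(4-methoxybenzyl)oxy]methyl}-2,6-dimethyl-5-(prop-1-en-2-yl)cyclohex-2-en-1-one; C18H2OPMB trans and C19 methyl cis to isopropenyl | CC1=CC[C@@H](C(C)=C)[C@](C)(COCc2ccc(OC)cc2)C1=O | intermediate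
6 | α-methoxy hydroperoxide of 5 (isopropenyl replaced by C(CH3)(OCH3)OOH) | CC1=CC[C@@H](C(C)(OC)OO)[C@](C)(COCc2ccc(OC)cc2)C1=O | intermediate
7 | ring A enone acetate: as 5 with OAc in place of isopropenyl, same orientation (C3–OAc trans to C18) | CC1=CC[C@@H](OC(C)=O)[C@](C)(COCc2ccc(OC)cc2)C1=O | intermediate
8 | lithium C5–C10 enolate from 1,4-reduction of 7 | CC1=C(O[Li])[C@@](C)(COCc2ccc(OC)cc2)[C@H](OC(C)=O)CC1 | intermediate
9 | enol triflate: C5(OTf)=C10(CH3), C3–OAc, C4(CH3)(CH2OPMB) | CC1=C(OS(=O)(=O)C(F)(F)F)[C@@](C)(COCc2ccc(OC)cc2)[C@H](OC(C)=O)CC1 | intermediate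
10 | hydroxy enol triflate (C3–OH) | CC1=C(OS(=O)(=O)C(F)(F)F)[C@@](C)(COCc2ccc(OC)cc2)[C@H](O)CC1 | intermediate
11 | acetal triflate: trans-fused 2-(4-methoxyphenyl)-1,3-dioxane over O3–C3–C4–C18–O18, aryl equatorial, C19 axial | CC1=C(OS(=O)(=O)C(F)(F)F)[C@@]2(C)CO[C@H](c3ccc(OC)cc3)O[C@@H]2CC1 | intermediate
12 | ring A allylic alcohol: C5(CH2OH)=C10(CH3) with the acetal of 11 | CC1=C(CO)[C@@]2(C)CO[C@H](c3ccc(OC)cc3)O[C@@H]2CC1 | intermediate
13 | 5-chloropent-1-yne | C#CCCCCl | starting material
14 | (E)-(5-chloro-2-methylpent-1-en-1-yl)dimethylalane | ClCCC/C(C)=C/[Al](C)C | intermediate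
15 | (E)-6-chloro-3-methylhex-2-en-1-ol | ClCCC/C(C)=C/CO | intermediate
16 | tert-butyl{[(E)-6-chloro-3-methylhex-2-en-1-yl]oxy}diphenylsilane | ClCCC/C(C)=C/CO[Si](c1ccccc1)(c1ccccc1)C(C)(C)C | intermediate
17 | alkylmagnesium chloride from 16 | Cl[Mg]CCC/C(C)=C/CO[Si](c1ccccc1)(c1ccccc1)C(C)(C)C | intermediate
18 | (E)-7-[(tert-butyldiphenylsilyl)oxy]-5-methylhept-5-enoic acid | OC(=O)CCC/C(C)=C/CO[Si](c1ccccc1)(c1ccccc1)C(C)(C)C | intermediate
19 | ester of allylic alcohol 12 with acid 18 | CC1=C(COC(=O)CCC/C(C)=C/CO[Si](c4ccccc4)(c5ccccc5)C(C)(C)C)[C@@]2(C)CO[C@H](c3ccc(OC)cc3)O[C@@H]2CC1 | intermediate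
20 | trimethylsilyl ketene acetal of 19 | CC1=C(COC(O[Si](C)(C)C)=CCC/C(C)=C/CO[Si](c4ccccc4)(c5ccccc5)C(C)(C)C)[C@@]2(C)CO[C@H](c3ccc(OC)cc3)O[C@@H]2CC1 | intermediate
21 | trimethylsilyl ester of 22 | C=C1[C@@]2(C)CO[C@H](c3ccc(OC)cc3)O[C@@H]2CC[C@@]1(C)C(C(=O)O[Si](C)(C)C)CC/C(C)=C/CO[Si](c4ccccc4)(c5ccccc5)C(C)(C)C | intermediate
22 | rearranged acid: ring A with exocyclic C5=C6, quaternary C10 (C20 cis to C19), C9 bearing COOH (C8) and the side chain; C9 epimers | C=C1[C@@]2(C)CO[C@H](c3ccc(OC)cc3)O[C@@H]2CC[C@@]1(C)C(C(=O)O)CC/C(C)=C/CO[Si](c4ccccc4)(c5ccccc5)C(C)(C)C | intermediate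
23 | methyl ketone (C8=O, C7 = CH3); C9 epimers | C=C1[C@@]2(C)CO[C@H](c3ccc(OC)cc3)O[C@@H]2CC[C@@]1(C)C(C(C)=O)CC/C(C)=C/CO[Si](c4ccccc4)(c5ccccc5)C(C)(C)C | intermediate
24 | trimethylsilyl enol ether of 23 (C7=C8) | C=C1[C@@]2(C)CO[C@H](c3ccc(OC)cc3)O[C@@H]2CC[C@@]1(C)C(C(=C)O[Si](C)(C)C)CC/C(C)=C/CO[Si](c4ccccc4)(c5ccccc5)C(C)(C)C | intermediate
25 | bromomethyl ketone (C7H2Br); C9 epimers | C=C1[C@@]2(C)CO[C@H](c3ccc(OC)cc3)O[C@@H]2CC[C@@]1(C)C(C(=O)CBr)CC/C(C)=C/CO[Si](c4ccccc4)(c5ccccc5)C(C)(C)C | intermediate
26 | trans-decalin C8 ketone, mixture of C9 epimers | O=C1CC[C@H]2[C@@](C)(CC[C@H]3O[C@@H](c4ccc(OC)cc4)OC[C@]23C)C1CC/C(C)=C/CO[Si](c5ccccc5)(c6ccccc6)C(C)(C)C | intermediate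
27 | trans-decalin C8 ketone with equatorial C9 side chain (C5, C9, C10 as in the target) | O=C1CC[C@H]2[C@@](C)(CC[C@H]3O[C@@H](c4ccc(OC)cc4)OC[C@]23C)[C@@H]1CC/C(C)=C/CO[Si](c5ccccc5)(c6ccccc6)C(C)(C)C | intermediate
28 | 8(17)-methylene decalin with acetal and TBDPS ether | C=C1CC[C@H]2[C@@](C)(CC[C@H]3O[C@@H](c4ccc(OC)cc4)OC[C@]23C)[C@@H]1CC/C(C)=C/CO[Si](c5ccccc5)(c6ccccc6)C(C)(C)C | intermediate
29 | C3,C18-diol, C15 TBDPS ether | C=C1CC[C@H]2[C@@](C)(CC[C@@H](O)[C@]2(C)CO)[C@@H]1CC/C(C)=C/CO[Si](c3ccccc3)(c4ccccc4)C(C)(C)C | intermediate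
30 | C18 TBS ether, C15 TBDPS ether, free C3–OH | C=C1CC[C@H]2[C@@](C)(CC[C@@H](O)[C@]2(C)CO[Si](C)(C)C(C)(C)C)[C@@H]1CC/C(C)=C/CO[Si](c3ccccc3)(c4ccccc4)C(C)(C)C | intermediate
31 | C3 angelate of 30 | C=C1CC[C@H]2[C@@](C)(CC[C@@H](OC(=O)/C(C)=C\C)[C@]2(C)CO[Si](C)(C)C(C)(C)C)[C@@H]1CC/C(C)=C/CO[Si](c3ccccc3)(c4ccccc4)C(C)(C)C | intermediate
32 | CNP0118197.1, (3R,4S,5S,9R,10S,13E)-3-[(Z)-2-methylbut-2-enoyloxy]labda-8(17),13-diene-15,18-diol (ent-labdane) | C=C1CC[C@H]2[C@@](C)(CC[C@@H](OC(=O)/C(C)=C\C)[C@]2(C)CO)[C@@H]1CC/C(C)=C/CO | target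

**Step count and risks**
Total steps: 20. Longest linear sequence: 17 (steps 1–7 and 11–20).

Steps most likely to fail:

1. Step 12. The [3,3] shift may deliver C9 to the α face of C10 (insufficient facial bias from the axial C19 methyl), or the hindered ester enolate may decompose before the tetrasubstituted alkene reacts. The fallback replaces substrate control by reagent control and sets out from ester 19. Enolisation at −78 °C in CH2Cl2 with (S,S)-2-bromo-1,3-bis{[3,5-bis(trifluoromethyl)phenyl]sulfonyl}-4,5-diphenyl-1,3,2-diazaborolidine and Et3N (or its antipode, whichever is the matched controller) should give the boron ketene acetal F1. This rearranges between −20 and 4 °C under control of the C2-symmetric sulfonamide to the acyloxyborane F2, and aqueous work-up returns to the route at acid 22.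

2. Step 15. Hydrogen transfer to the C7 radical may occur before ring closure, or hydrogen may be delivered to the α face of C5. The fallback closes the same C6–C7 bond by a polar enolate alkylation and sets out from acid 22. Coupling with MeNH(OMe)·HCl (EDC·HCl, HOBt, i-Pr2NEt) gives the N-methoxy-N-methylamide F3. Hydroboration of the exocyclic methylene with 9-BBN (THF, 60 °C; NaBO3) puts boron on C6 and hydrogen on the β face of C5, opposite the axial methyls, and gives the primary alcohol F4. I2, PPh3 and imidazole give the iodide F5, and MeMgBr gives the iodo methyl ketone F6. LiN(i-Pr)2 (THF, −78 → 25 °C) generates the kinetic methyl enolate, which closes ring B by 6-exo-tet alkylation at C6 to the decalones 26. Equilibration with NaOMe comes back to the route at ketone 27.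

3. Step 7. Transfer of the sp3 hydroxymethyl group from tin to the hindered vinylpalladium intermediate may be slow, with competing reduction or hydrolysis of the triflate. The fallback brings C6 in as carbon monoxide and sets out from triflate 11. Methoxycarbonylation (Pd(OAc)2, dppf, CO 1 atm, MeOH, Et3N, DMF, 60 °C) gives the methyl ester F7, and reduction with i-Bu2AlH (CH2Cl2, −78 °C) comes back to the route at allylic alcohol 12.

**Further compounds**
F1 | step 12 | boron ketene acetal of 19 with the (S,S)-diazaborolidine controller | CC1=C(COC(=CCC/C(C)=C/CO[Si](c4ccccc4)(c5ccccc5)C(C)(C)C)OB6N(S(=O)(=O)c7cc(C(F)(F)F)cc(C(F)(F)F)c7)[C@@H](c7ccccc7)[C@H](c7ccccc7)N6S(=O)(=O)c6cc(C(F)(F)F)cc(C(F)(F)F)c6)[C@@]2(C)CO[C@H](c3ccc(OC)cc3)O[C@@H]2CC1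
F2 | step 12 | acyloxyborane of acid 22 with the (S,S)-diazaborolidine controller | C=C1[C@@]2(C)CO[C@H](c3ccc(OC)cc3)O[C@@H]2CC[C@@]1(C)C(C(=O)OB6N(S(=O)(=O)c7cc(C(F)(F)F)cc(C(F)(F)F)c7)[C@@H](c7ccccc7)[C@H](c7ccccc7)N6S(=O)(=O)c6cc(C(F)(F)F)cc(C(F)(F)F)c6)CC/C(C)=C/CO[Si](c4ccccc4)(c5ccccc5)C(C)(C)C
F3 | step 15 | N-methoxy-N-methylamide of acid 22 | C=C1[C@@]2(C)CO[C@H](c3ccc(OC)cc3)O[C@@H]2CC[C@@]1(C)C(C(=O)N(C)OC)CC/C(C)=C/CO[Si](c4ccccc4)(c5ccccc5)C(C)(C)C
F4 | step 15 | primary C6 alcohol with C5–H trans to C20 (hydroboration product of F3) | OC[C@@H]1[C@@]2(C)CO[C@H](c3ccc(OC)cc3)O[C@@H]2CC[C@@]1(C)C(C(=O)N(C)OC)CC/C(C)=C/CO[Si](c4ccccc4)(c5ccccc5)C(C)(C)C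
F5 | step 15 | primary C6 iodide from F4 | IC[C@@H]1[C@@]2(C)CO[C@H](c3ccc(OC)cc3)O[C@@H]2CC[C@@]1(C)C(C(=O)N(C)OC)CC/C(C)=C/CO[Si](c4ccccc4)(c5ccccc5)C(C)(C)C
F6 | step 15 | C6 iodo methyl ketone | IC[C@@H]1[C@@]2(C)CO[C@H](c3ccc(OC)cc3)O[C@@H]2CC[C@@]1(C)C(C(C)=O)CC/C(C)=C/CO[Si](c4ccccc4)(c5ccccc5)C(C)(C)C
F7 | step 7 | methyl ester at C6 (carbonylation product of 11) | CC1=C(C(=O)OC)[C@@]2(C)CO[C@H](c3ccc(OC)cc3)O[C@@H]2CC1
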